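**Plan**

1. Numbering used throughout (germacrane): C6 = lactone O–CH, C7 = ring-fusion CH, C8 = CHOH, C2 = CH–O-tigloyl, C4=C5 and C1=C10 = ring alkenes, C11/C12/C13 = lactone α-carbon/C=O/=CH2, C14 = methyl on C10, C15 = CH2OAc; TBS = tert-butyl(dimethyl)silyl.
2. Enabling feature: the lactone oxygen sits on C6, which is allylic to the C4=C5 alkene, and the lactone α-carbon C11 sits on the neighbouring C7. The methylene-butyrolactone ring with its C4=C5 vinyl arm is therefore the 1,2-carbo-oxygenation adduct of a C4=C5–C6=C7 diene and 2-bromoacrylic acid.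
3. Cuts: the two esters; C1=C10 (ring-closing metathesis); O–C6 and C11–C7 together (annulation); C5–C6 (Sonogashira, then alkyne semireduction); C1–C2 and C8–C9 (asymmetric carbonyl additions); C3–C4 (carbomagnesiation of propargyl alcohol).
4. Forward: two linear fragments (C1–C5/C15 and C6–C10/C14) are joined to an acyclic dienyl chain; the five-membered lactone ring is formed first, the ten-membered ring second, and the acyl pattern is set last.
5. Stereochemistry: C8 by catalyst-controlled methallylboration; C7 and C6 relayed from C8 in the annulation; C2 by catalyst-controlled alkenylzinc addition; C4=C5 geometry from anti-carbomagnesiation; ring-cis C1=C10 geometry from strain control in the metathesis.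

Key step: step 10

Assumption: the facial sense of the two catalyst-controlled additions follows the accepted transition-state models ((R)-TRIP: Re face of aldehyde 12; (+)-MIB: Re face of aldehyde 7); if either proves opposite, the enantiomeric catalyst is used and nothing else changes.

**Route**

Step 1
Reactants: 1 prop-2-yn-1-ol; 2 allylmagnesium bromide
Product: 4 (2Z)-2-(iodomethylidene)pent-4-en-1-ol, via 4-(prop-2-en-1-yl)-2,5-dihydro-1,2-oxamagnesole 3 (not isolated)
Conditions: 2 (2.5 equiv), CuI (10 mol %), Et2O/THF, -20 °C to rt; then I2, -78 to 0 °C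
Reagents that add atoms: iodine, II
Why: Alkoxide-directed, copper-catalysed anti-carbomagnesiation of a propargylic alcohol should place the allyl group on the internal alkyne carbon and magnesium on the terminal carbon cis to CH2O (chelate 3), and iodinolysis with retention fixes the C4=C5 geometry of the target (iodine, later C6, cis to C15).

Step 2
Reactants: 4 (2Z)-2-(iodomethylidene)pent-4-en-1-ol
Product: 5 tert-butyl{[(2Z)-2-(iodomethylidene)pent-4-en-1-yl]oxy}dimethylsilane
Conditions: TBSCl, imidazole, CH2Cl2, 0 °C to rt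
Reagents that add atoms: tert-butyl(chloro)dimethylsilane, CC(C)(C)[Si](C)(C)Cl
Why: Standard silylation of a primary alcohol gives a C15–O protecting group that cannot ionise under the later palladium steps.

Step 3
Reactants: 5 tert-butyl{[(2Z)-2-(iodomethylidene)pent-4-en-1-yl]oxy}dimethylsilane
Product: 7 (3Z)-3-(TBSO-methyl)-4-iodobut-3-enal, via (4Z)-4-(TBSO-methyl)-5-iodopent-4-ene-1,2-diol 6 (not isolated)
Conditions: OsO4 (2 mol %), NaIO4 (4 equiv), 2,6-lutidine, dioxane/H2O 3:1, rt
Reagents that add atoms: osmium tetroxide, O=[Os](=O)(=O)=O (catalytic, oxygen replenished by sodium periodate, [Na+].[O-]I(=O)(=O)=O)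
Why: In this Lemieux–Johnson cleavage OsO4 should dihydroxylate the monosubstituted alkene in preference to the iodine-deactivated, hindered trisubstituted one, and periodate cleaves diol 6 to the C2 aldehyde, with lutidine buffering against conjugation.

Step 4
Reactants: 8 hex-1-yne; 7 (3Z)-3-(TBSO-methyl)-4-iodobut-3-enal
Product: 11 (1Z,4S,5E)-2-(TBSO-methyl)-1-iododeca-1,5-dien-4-ol, via dicyclohexyl[(1E)-hex-1-en-1-yl]borane 9 (not isolated), via ethyl[(1E)-hex-1-en-1-yl]zinc 10 (not isolated)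
Conditions: 8, Cy2BH, toluene, 0 °C to rt; Et2Zn, -78 °C; (+)-MIB (5 mol %), then 7, -20 to 0 °C; aq. work-up
Reagents that add atoms: none
Why: Hydroboration, boron-to-zinc exchange and amino-alcohol-catalysed enantioselective alkenylzinc addition to an aldehyde should deliver the alkenyl group to the Re face and set C2 (S); the new alkenyl CH becomes C1 and is the handle for the metathesis.

Step 5
Reactants: 12 3-(trimethylsilyl)prop-2-ynal; 13 4,4,5,5-tetramethyl-2-(2-methylprop-2-en-1-yl)-1,3,2-dioxaborolane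
Product: 14 (3R)-5-methyl-1-(trimethylsilyl)hex-5-en-1-yn-3-ol
Conditions: (R)-TRIP (5 mol %), 4 Å MS, toluene, -40 °C; aq. work-up
Reagents that add atoms: none
Why: Chiral phosphoric acid-catalysed allylboration through a chair transition state should add the methallyl group to the Re face and set C8 (R), the one stereocentre that later steers C7 and C6.

Step 6
Reactants: 14 (3R)-5-methyl-1-(trimethylsilyl)hex-5-en-1-yn-3-ol
Product: 15 tert-butyl(dimethyl){[(3R)-5-methyl-1-(trimethylsilyl)hex-5-en-1-yn-3-yl]oxy}silane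
Conditions: TBSCl, imidazole, DMF, rt
Reagents that add atoms: tert-butyl(chloro)dimethylsilane, CC(C)(C)[Si](C)(C)Cl
Why: Standard silylation of the secondary alcohol; the bulky silyl ether is also the shielding group for step 10.

Step 7
Reactants: 15 tert-butyl(dimethyl){[(3R)-5-methyl-1-(trimethylsilyl)hex-5-en-1-yn-3-yl]oxy}silane
Product: 16 tert-butyl(dimethyl){[(3R)-5-methylhex-5-en-1-yn-3-yl]oxy}silane
Conditions: K2CO3 (cat.), MeOH, rt
Reagents that add atoms: none
Why: Base-catalysed methanolysis cleaves the alkynyl C–Si bond selectively and leaves the O-TBS ether untouched.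

Step 8
Reactants: 16 tert-butyl(dimethyl){[(3R)-5-methylhex-5-en-1-yn-3-yl]oxy}silane; 11 (1Z,4S,5E)-2-(TBSO-methyl)-1-iododeca-1,5-dien-4-ol
Product: 17 (5E,7S,9Z,13R)-13-(TBSO)-9-(TBSO-methyl)-15-methylhexadeca-5,9,15-trien-11-yn-7-ol
Conditions: Pd(PPh3)2Cl2 (3 mol %), CuI (6 mol %), Et3N, THF, rt
Reagents that add atoms: none
Why: Sonogashira coupling forms C5–C6 with retention of the vinyl iodide geometry and tolerates the free allylic alcohol.

Step 9
Reactants: 17 (5E,7S,9Z,13R)-13-(TBSO)-9-(TBSO-methyl)-15-methylhexadeca-5,9,15-trien-11-yn-7-ol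
Product: 18 (5E,7S,9Z,11Z,13R)-13-(TBSO)-9-(TBSO-methyl)-15-methylhexadeca-5,9,11,15-tetraen-7-ol
Conditions: Zn dust activated with Cu(OAc)2 and AgNO3, MeOH/H2O 1:1, 45 °C
Reagents that add atoms: none
Why: Zinc–copper–silver semireduction (Boland conditions) of a conjugated enyne should deliver both hydrogens syn to give the Z C6=C7 alkene without touching the isolated alkenes.

Step 10
Reactants: 18 (5E,7S,9Z,11Z,13R)-13-(TBSO)-9-(TBSO-methyl)-15-methylhexadeca-5,9,11,15-tetraen-7-ol; 19 2-bromoprop-2-enoic acid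
Product: 20 (4S,5R)-4-[(1R)-1-(TBSO)-3-methylbut-3-en-1-yl]-5-[(1Z,4S,5E)-2-(TBSO-methyl)-4-hydroxydeca-1,5-dien-1-yl]-3-methylideneoxolan-2-one
Conditions: Pd2(dba)3 (5 mol %), dppf (12 mol %), Ag2CO3 (1.0 equiv), 19 (1.5 equiv, slow addition), MeCN, 60 °C
Reagents that add atoms: none
Why: Proposed new method: oxidative addition of the C–Br bond of 19 to zerovalent palladium gives a 1-carboxyvinyl–palladium species that inserts the C6=C7 alkene of 18 syn, carbon to the CH terminus C7 (the other diene terminus C4 is fully substituted), and the resulting cationic η3-allyl complex over C6–C5–C4 is captured at C6 by the tethered carboxylate; the closest known reaction type is the Larock-type palladium-catalysed heteroannulation of 1,3-dienes by aryl or vinylic halides bearing an OH, NHR or CO2H group, which has not been shown for an internal Z-diene with an allylic stereocentre. The lactone ring closes in a 5-exo sense at the proximal allyl terminus (O onto C6) and not at the tertiary terminus C4, which leaves the C4=C5 alkene outside the ring with its geometry, because the s-trans diene gives the syn-allyl complex and no σ-complex at tertiary C4 is required. C7 is set by 1,2-induction from C8: the Z-alkene holds the C8–H bond in the alkene plane by A(1,3) strain, and the vinyl–palladium unit should add to the face anti to the bulky OTBS group, which places C11 anti to O8 as in the target. C6 is set by the mode of C–O bond formation: with the chelating diphosphine and the silver halide scavenger the allyl complex is cationic and coordinatively saturated, so the carboxylate should attack anti to palladium after rotation about C6–C7, and syn insertion plus anti attack on a Z-alkene is a net anti addition that gives the 6,7-trans lactone. The step needs chemoselectivity for the conjugated diene over the 1,1-disubstituted and allylic-alcohol alkenes, which rests on the faster insertion of a diene that leads to a stabilised allyl complex.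

Step 11
Reactants: 20 (4S,5R)-4-[(1R)-1-(TBSO)-3-methylbut-3-en-1-yl]-5-[(1Z,4S,5E)-2-(TBSO-methyl)-4-hydroxydeca-1,5-dien-1-yl]-3-methylideneoxolan-2-one
Product: 21 (4S,5R)-4-[(1R)-1-(TBSO)-3-methylbut-3-en-1-yl]-5-[(1Z,4S,5E)-2-(TBSO-methyl)-4-{[(2E)-2-methylbut-2-enoyl]oxy}deca-1,5-dien-1-yl]-3-methylideneoxolan-2-one
Conditions: tigloyl chloride, pyridine, DMAP (cat.), CH2Cl2, 0 °C
Reagents that add atoms: (2E)-2-methylbut-2-enoyl chloride, C/C=C(\C)C(Cl)=O
Why: Acylation of the only free hydroxyl (C2) installs the tiglate with retention at C2 under conditions too mild to epimerise C7.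

Step 12
Reactants: 21 (4S,5R)-4-[(1R)-1-(TBSO)-3-methylbut-3-en-1-yl]-5-[(1Z,4S,5E)-2-(TBSO-methyl)-4-{[(2E)-2-methylbut-2-enoyl]oxy}deca-1,5-dien-1-yl]-3-methylideneoxolan-2-one
Product: 22 (3aS,4R,6Z,8S,10Z,11aR)-4-(TBSO)-10-(TBSO-methyl)-6-methyl-3-methylidene-2-oxo-2,3,3a,4,5,8,9,11a-octahydrocyclodeca[b]furan-8-yl (2E)-2-methylbut-2-enoate
Conditions: second-generation Grubbs catalyst (H2IMes)(PCy3)Cl2Ru=CHPh (15 mol %), 1,4-benzoquinone (30 mol %), toluene (1 mM), 90 °C
Reagents that add atoms: none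
Why: In this ring-closing metathesis the carbene should load at the disubstituted alkenyl end and close onto the 1,1-disubstituted alkene with loss of hex-1-ene; a ten-membered ring should form the less strained ring-cis trisubstituted alkene, which is the C1=C10 geometry of the target, while the electron-poor methylene lactone and the trisubstituted alkenes should stay out.

Step 13
Reactants: 22 (3aS,4R,6Z,8S,10Z,11aR)-4-(TBSO)-10-(TBSO-methyl)-6-methyl-3-methylidene-2-oxo-2,3,3a,4,5,8,9,11a-octahydrocyclodeca[b]furan-8-yl (2E)-2-methylbut-2-enoate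
Product: 23 (3aR,4R,6Z,8S,10Z,11aR)-4-hydroxy-10-(hydroxymethyl)-6-methyl-3-methylidene-2-oxo-2,3,3a,4,5,8,9,11a-octahydrocyclodeca[b]furan-8-yl (2E)-2-methylbut-2-enoate
Conditions: HF·pyridine, pyridine, THF, 0 °C to rt
Reagents that add atoms: none
Why: Buffered fluoride desilylation removes both TBS ethers and should leave the allylic lactone, the tiglate and the methylene lactone intact.

Step 14
Reactants: 23 (3aR,4R,6Z,8S,10Z,11aR)-4-hydroxy-10-(hydroxymethyl)-6-methyl-3-methylidene-2-oxo-2,3,3a,4,5,8,9,11a-octahydrocyclodeca[b]furan-8-yl (2E)-2-methylbut-2-enoate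
Product: 24 (3aR,4R,6Z,8S,10Z,11aR)-10-(acetoxymethyl)-4-hydroxy-6-methyl-3-methylidene-2-oxo-2,3,3a,4,5,8,9,11a-octahydrocyclodeca[b]furan-8-yl (2E)-2-methylbut-2-enoate (CNP0129394.2)
Conditions: AcCl (1.1 equiv), 2,4,6-collidine, CH2Cl2, -78 °C
Reagents that add atoms: acetyl chloride, CC(Cl)=O
Why: Acetyl chloride with a hindered pyridine base at low temperature should acylate the primary allylic C15 hydroxyl in preference to the hindered secondary C8 hydroxyl.

**Compound list**

1 | prop-2-yn-1-ol | C#CCO | starting material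
2 | allylmagnesium bromide | C=CC[Mg]Br | starting material
3 | 4-(prop-2-en-1-yl)-2,5-dihydro-1,2-oxamagnesole | C=CCC1=C[Mg]OC1 | intermediate
4 | (2Z)-2-(iodomethylidene)pent-4-en-1-ol | I/C=C(\CO)CC=C | intermediate
5 | tert-butyl{[(2Z)-2-(iodomethylidene)pent-4-en-1-yl]oxy}dimethylsilane | I/C=C(\CO[Si](C)(C)C(C)(C)C)CC=C | intermediate
6 | (4Z)-4-({[tert-butyl(dimethyl)silyl]oxy}methyl)-5-iodopent-4-ene-1,2-diol | I/C=C(\CO[Si](C)(C)C(C)(C)C)CC(O)CO | intermediate
7 | (3Z)-3-({[tert-butyl(dimethyl)silyl]oxy}methyl)-4-iodobut-3-enal | I/C=C(\CO[Si](C)(C)C(C)(C)C)CC=O | intermediate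
8 | hex-1-yne | C#CCCCC | starting material
9 | dicyclohexyl[(1E)-hex-1-en-1-yl]borane | CCCC/C=C/B(C1CCCCC1)C1CCCCC1 | intermediate
10 | ethyl[(1E)-hex-1-en-1-yl]zinc | CCCC/C=C/[Zn]CC | intermediate
11 | (1Z,4S,5E)-2-({[tert-butyl(dimethyl)silyl]oxy}methyl)-1-iododeca-1,5-dien-4-ol | I/C=C(\CO[Si](C)(C)C(C)(C)C)C[C@H](O)/C=C/CCCC | intermediate
12 | 3-(trimethylsilyl)prop-2-ynal | C[Si](C)(C)C#CC=O | starting material
13 | 4,4,5,5-tetramethyl-2-(2-methylprop-2-en-1-yl)-1,3,2-dioxaborolane | C=C(C)CB1OC(C)(C)C(C)(C)O1 | starting material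
14 | (3R)-5-methyl-1-(trimethylsilyl)hex-5-en-1-yn-3-ol | C=C(C)C[C@@H](O)C#C[Si](C)(C)C | intermediate
15 | tert-butyl(dimethyl){[(3R)-5-methyl-1-(trimethylsilyl)hex-5-en-1-yn-3-yl]oxy}silane | C=C(C)C[C@@H](O[Si](C)(C)C(C)(C)C)C#C[Si](C)(C)C | intermediate
16 | tert-butyl(dimethyl){[(3R)-5-methylhex-5-en-1-yn-3-yl]oxy}silane | C=C(C)C[C@@H](O[Si](C)(C)C(C)(C)C)C#C | intermediate
17 | (5E,7S,9Z,13R)-13-{[tert-butyl(dimethyl)silyl]oxy}-9-({[tert-butyl(dimethyl)silyl]oxy}methyl)-15-methylhexadeca-5,9,15-trien-11-yn-7-ol | C=C(C)C[C@@H](O[Si](C)(C)C(C)(C)C)C#C/C=C(\CO[Si](C)(C)C(C)(C)C)C[C@H](O)/C=C/CCCC | intermediate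
18 | (5E,7S,9Z,11Z,13R)-13-{[tert-butyl(dimethyl)silyl]oxy}-9-({[tert-butyl(dimethyl)silyl]oxy}methyl)-15-methylhexadeca-5,9,11,15-tetraen-7-ol | C=C(C)C[C@@H](O[Si](C)(C)C(C)(C)C)/C=C\C=C(/CO[Si](C)(C)C(C)(C)C)C[C@H](O)/C=C/CCCC | intermediate
19 | 2-bromoprop-2-enoic acid | C=C(Br)C(=O)O | starting material
20 | (4S,5R)-4-[(1R)-1-{[tert-butyl(dimethyl)silyl]oxy}-3-methylbut-3-en-1-yl]-5-[(1Z,4S,5E)-2-({[tert-butyl(dimethyl)silyl]oxy}methyl)-4-hydroxydeca-1,5-dien-1-yl]-3-methylideneoxolan-2-one | C=C1C(=O)O[C@H](/C=C(\CO[Si](C)(C)C(C)(C)C)C[C@H](O)/C=C/CCCC)[C@H]1[C@H](O[Si](C)(C)C(C)(C)C)CC(C)=C | intermediate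
21 | (4S,5R)-4-[(1R)-1-{[tert-butyl(dimethyl)silyl]oxy}-3-methylbut-3-en-1-yl]-5-[(1Z,4S,5E)-2-({[tert-butyl(dimethyl)silyl]oxy}methyl)-4-{[(2E)-2-methylbut-2-enoyl]oxy}deca-1,5-dien-1-yl]-3-methylideneoxolan-2-one | C=C1C(=O)O[C@H](/C=C(\CO[Si](C)(C)C(C)(C)C)C[C@H](OC(=O)/C(C)=C/C)/C=C/CCCC)[C@H]1[C@H](O[Si](C)(C)C(C)(C)C)CC(C)=C | intermediate
22 | (3aS,4R,6Z,8S,10Z,11aR)-4-{[tert-butyl(dimethyl)silyl]oxy}-10-({[tert-butyl(dimethyl)silyl]oxy}methyl)-6-methyl-3-methylidene-2-oxo-2,3,3a,4,5,8,9,11a-octahydrocyclodeca[b]furan-8-yl (2E)-2-methylbut-2-enoate | C=C1C(=O)O[C@@H]2/C=C(\CO[Si](C)(C)C(C)(C)C)C[C@H](OC(=O)/C(C)=C/C)/C=C(/C)C[C@@H](O[Si](C)(C)C(C)(C)C)[C@@H]12 | intermediate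
23 | (3aR,4R,6Z,8S,10Z,11aR)-4-hydroxy-10-(hydroxymethyl)-6-methyl-3-methylidene-2-oxo-2,3,3a,4,5,8,9,11a-octahydrocyclodeca[b]furan-8-yl (2E)-2-methylbut-2-enoate | C=C1C(=O)O[C@@H]2/C=C(\CO)C[C@H](OC(=O)/C(C)=C/C)/C=C(/C)C[C@@H](O)[C@@H]12 | intermediate
24 | (3aR,4R,6Z,8S,10Z,11aR)-10-(acetoxymethyl)-4-hydroxy-6-methyl-3-methylidene-2-oxo-2,3,3a,4,5,8,9,11a-octahydrocyclodeca[b]furan-8-yl (2E)-2-methylbut-2-enoate | C=C1C(=O)O[C@@H]2/C=C(\COC(C)=O)C[C@H](OC(=O)/C(C)=C/C)/C=C(/C)C[C@@H](O)[C@@H]12 | target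

**Step count and risks**

Total steps: 14. Longest linear sequence: 11 (steps 1–4, then 8–14).

Steps most likely to fail:

1. Step 10 (annulation). What may go wrong: addition of the vinyl–palladium unit to the wrong diene face; inner-sphere C–O bond formation leading to the cis-lactone; loss of the C4=C5 geometry by allyl isomerisation; Heck-type insertion at the isolated alkenes. Fallback with known chemistry, setting out from 16 and 11 and returning at 20: metal-mediated allylation of an aldehyde by a 3-substituted 2-(bromomethyl)acrylate, followed by lactonisation. Alkyne 16 is deprotonated (n-BuLi, THF, -78 °C) and trapped with methyl chloroformate to give methyl (4R)-4-(TBSO)-6-methylhept-6-en-2-ynoate F1. Syn-hydroalumination (iBu2AlH, HMPA) and trapping of the α-aluminoacrylate with formaldehyde gives methyl (2Z,4R)-4-(TBSO)-2-(hydroxymethyl)-6-methylhepta-2,6-dienoate F2. Appel bromination (CBr4, PPh3) converts it into methyl (2E,4R)-2-(bromomethyl)-4-(TBSO)-6-methylhepta-2,6-dienoate F3. Vinyl iodide 11 is converted by iodine–lithium exchange on its lithium alkoxide (t-BuLi, 3 equiv, -78 °C) and formylation with DMF into (2Z,5S,6E)-3-(TBSO-methyl)-5-hydroxyundeca-2,6-dienal F4. CrCl2-mediated coupling of F3 with F4 through a chair transition state (anti-selective) should give methyl (3S,4R,5Z,8S,9E)-3-[(1R)-1-(TBSO)-3-methylbut-3-en-1-yl]-6-(TBSO-methyl)-4,8-dihydroxy-2-methylidenetetradeca-5,9-dienoate F5, which lactonises with PPTS to 20.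

2. Step 12 (ring-closing metathesis). What may go wrong: slow loading of the ruthenium carbene at the hindered allylic-ester alkene, oligomerisation, competing metathesis at the methylene lactone, or formation of the ring-trans isomer. Fallback, setting out from 20 and returning at 22: the order of acylation and ring closure is exchanged. The free allylic alcohol 20, whose hydroxyl assists carbene transfer and whose carbinol end is unhindered, is cyclised with the second-generation Hoveyda–Grubbs catalyst (H2IMes)Cl2Ru=CH(2-iPrO-C6H4) at high dilution to (3aS,4R,6Z,8S,10Z,11aR)-4-(TBSO)-10-(TBSO-methyl)-8-hydroxy-6-methyl-3-methylidene-3a,4,5,8,9,11a-hexahydrocyclodeca[b]furan-2(3H)-one F6. F6 is then acylated with tigloyl chloride (pyridine, DMAP) to give 22.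

3. Step 4 (asymmetric alkenylation). What may go wrong: enolisation and conjugation of the β,γ-unsaturated aldehyde under the zinc alkoxide conditions, and insufficient enantioselection. Fallback, setting out from 7 and returning at 11: the stereocentre is set by reagent-controlled ketone reduction instead. Uncatalysed addition of alkenylzinc 10 to 7 gives racemic (1Z,5E)-2-(TBSO-methyl)-1-iododeca-1,5-dien-4-ol F7. Dess–Martin oxidation gives (1Z,5E)-2-(TBSO-methyl)-1-iododeca-1,5-dien-4-one F8. Corey–Bakshi–Shibata reduction ((R)-Me-CBS oxazaborolidine, catecholborane, -78 °C), with the alkenyl group acting as the large substituent, should give 11.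

Further compounds
F1 | step 10 | methyl (4R)-4-{[tert-butyl(dimethyl)silyl]oxy}-6-methylhept-6-en-2-ynoate | C=C(C)C[C@@H](O[Si](C)(C)C(C)(C)C)C#CC(=O)OC
F2 | step 10 | methyl (2Z,4R)-4-{[tert-butyl(dimethyl)silyl]oxy}-2-(hydroxymethyl)-6-methylhepta-2,6-dienoate | C=C(C)C[C@@H](O[Si](C)(C)C(C)(C)C)/C=C(/CO)C(=O)OC
F3 | step 10 | methyl (2E,4R)-2-(bromomethyl)-4-{[tert-butyl(dimethyl)silyl]oxy}-6-methylhepta-2,6-dienoate | C=C(C)C[C@@H](O[Si](C)(C)C(C)(C)C)/C=C(/CBr)C(=O)OC
F4 | step 10 | (2Z,5S,6E)-3-({[tert-butyl(dimethyl)silyl]oxy}methyl)-5-hydroxyundeca-2,6-dienal | O=C/C=C(\CO[Si](C)(C)C(C)(C)C)C[C@H](O)/C=C/CCCC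
F5 | step 10 | methyl (3S,4R,5Z,8S,9E)-3-[(1R)-1-{[tert-butyl(dimethyl)silyl]oxy}-3-methylbut-3-en-1-yl]-6-({[tert-butyl(dimethyl)silyl]oxy}methyl)-4,8-dihydroxy-2-methylidenetetradeca-5,9-dienoate | C=C(C(=O)OC)[C@@H]([C@H](O)/C=C(\CO[Si](C)(C)C(C)(C)C)C[C@H](O)/C=C/CCCC)[C@H](O[Si](C)(C)C(C)(C)C)CC(C)=C
F6 | step 12 | (3aS,4R,6Z,8S,10Z,11aR)-4-{[tert-butyl(dimethyl)silyl]oxy}-10-({[tert-butyl(dimethyl)silyl]oxy}methyl)-8-hydroxy-6-methyl-3-methylidene-3a,4,5,8,9,11a-hexahydrocyclodeca[b]furan-2(3H)-one | C=C1C(=O)O[C@@H]2/C=C(\CO[Si](C)(C)C(C)(C)C)C[C@H](O)/C=C(/C)C[C@@H](O[Si](C)(C)C(C)(C)C)[C@@H]12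
F7 | step 4 | racemic (1Z,5E)-2-({[tert-butyl(dimethyl)silyl]oxy}methyl)-1-iododeca-1,5-dien-4-ol | I/C=C(\CO[Si](C)(C)C(C)(C)C)CC(O)/C=C/CCCC
F8 | step 4 | (1Z,5E)-2-({[tert-butyl(dimethyl)silyl]oxy}methyl)-1-iododeca-1,5-dien-4-one | I/C=C(\CO[Si](C)(C)C(C)(C)C)CC(=O)/C=C/CCCC
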